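**Retrosynthetic overview**

1. In abietane numbering the target has an aromatic ring C (C8, C9, C11–C14), a C7 ketone in ring B, and ring A (C1–C5, C10) bridged by the δ-lactone C10–C20–O–C19(=O)–C4–C5.
2. Last disconnections: the C11 oxygen (phenol → p-quinone → hydroquinone) and ring B at C7–C8 (Friedel–Crafts acylation on a symmetric 3,5-dimethoxy-4-isopropylphenyl group, which also frees 14-OH).
3. Key disconnection: C4–C5 and O–C20 together, back to an open-chain acid whose quaternary C10 carries an (E)-enoate (C5=C6–C7) and a CH2OTs group (C20). An enediolate Michael addition is followed by tosylate displacement by the same carboxyl group.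
4. Enabling feature: C5 is β to the C7 carbonyl and C20 lies 1,3-diaxial to C19 on ring A (3-oxabicyclo[3.3.1]nonan-2-one: bridgeheads C4/C10; bridges C5, C1–C3, C19–O–C20). One α-carboxy carbanion at C4 can therefore react first through carbon, then through oxygen.
5. C10 is set by desymmetrising a 2-aryl-2-alkylpropane-1,3-diol made from an aryl malonate. Ring order: C (purchased) → A and lactone ring together (step 11) → B (step 13).

Key step: step 11

Remark: abietane numbering (C1–C20) is used for all intermediates; bromide 4 is taken as a catalogue compound, and the methyl-bearing carbon (later C4) is carried as an epimer mixture until step 11 sets it.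

**Route**

Step 1
Reactants: 1 tert-butyl propanoate; 2 1,3-diiodopropane
Product: 3 tert-butyl (2RS)-5-iodo-2-methylpentanoate
Conditions: LDA (1.05 equiv), THF, −78 °C; then 2 (3 equiv), DMPU, −78 → −20 °C
Reagents that add atoms: none
Why: SN2 alkylation of the lithium ester enolate by a primary iodide, with excess diiodide limiting double substitution; the new stereocentre (later C4) is left racemic because enolisation in step 11 erases it.

Step 2
Reactants: 4 5-bromo-2-isopropyl-1,3-dimethoxybenzene; 5 dimethyl malonate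
Product: 6 dimethyl 2-(4-isopropyl-3,5-dimethoxyphenyl)malonate
Conditions: Pd(OAc)2 (2 mol %), t-Bu3P·HBF4 (4 mol %), K3PO4 (3 equiv), toluene, 80 °C
Reagents that add atoms: none
Why: palladium-catalysed α-arylation of a malonate with an aryl bromide lacking ortho substituents; mono-arylation is favoured because the product rests as its unreactive enolate, and no stereocentre is formed.

Step 3
Reactants: 6 dimethyl 2-(4-isopropyl-3,5-dimethoxyphenyl)malonate; 3 tert-butyl (2RS)-5-iodo-2-methylpentanoate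
Product: 7 dimethyl 2-[(4RS)-5-(tert-butoxy)-4-methyl-5-oxopentyl]-2-(4-isopropyl-3,5-dimethoxyphenyl)malonate
Conditions: NaH (1.1 equiv), DMF, 0 °C; then 3 (1.2 equiv), 60 °C
Reagents that add atoms: none
Why: malonate alkylation (SN2) builds the quaternary carbon that becomes C10, still prochiral because its two esters are identical; the tert-butyl ester α-hydrogen is far less acidic than the malonate and is untouched.

Step 4
Reactants: 7 dimethyl 2-[(4RS)-5-(tert-butoxy)-4-methyl-5-oxopentyl]-2-(4-isopropyl-3,5-dimethoxyphenyl)malonate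
Product: 8 tert-butyl (2RS)-7-hydroxy-6-(hydroxymethyl)-6-(4-isopropyl-3,5-dimethoxyphenyl)-2-methylheptanoate
Conditions: LiBH4 (4 equiv), MeOH (4 equiv), THF, 0 °C → rt
Reagents that add atoms: none
Why: borohydride reduction of both methyl esters to the prochiral 1,3-diol, chemoselective because lithium borohydride reduces methyl esters readily and tert-butyl esters only very slowly.

Step 5
Reactants: 8 tert-butyl (2RS)-7-hydroxy-6-(hydroxymethyl)-6-(4-isopropyl-3,5-dimethoxyphenyl)-2-methylheptanoate
Product: 9 tert-butyl (2RS,6S)-7-(benzoyloxy)-6-(hydroxymethyl)-6-(4-isopropyl-3,5-dimethoxyphenyl)-2-methylheptanoate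
Conditions: vinyl benzoate (5 equiv), Et2Zn (10 mol %), ProPhenol ligand (5 mol %, antipode that acylates the pro-S CH2OH), toluene, −15 °C
Reagents that add atoms: vinyl benzoate, C=COC(=O)c1ccccc1
Why: catalytic enantioselective desymmetrisation of a 2-aryl-2-alkylpropane-1,3-diol by dinuclear-zinc acyl transfer should set the quaternary stereocentre (C10) by discriminating the two enantiotopic hydroxymethyl groups; a benzoate is used because it resists 1,3-acyl migration.

Step 6
Reactants: 9 tert-butyl (2RS,6S)-7-(benzoyloxy)-6-(hydroxymethyl)-6-(4-isopropyl-3,5-dimethoxyphenyl)-2-methylheptanoate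
Product: 10 tert-butyl (2RS,6R)-7-(benzoyloxy)-6-formyl-6-(4-isopropyl-3,5-dimethoxyphenyl)-2-methylheptanoate
Conditions: Dess–Martin periodinane (1.3 equiv), NaHCO3, CH2Cl2, 0 °C → rt
Reagents that add atoms: none
Why: Dess–Martin oxidation of the neopentyl primary alcohol to an aldehyde that has no α-hydrogen and so can neither epimerise nor eliminate the benzoate.

Step 7
Reactants: 10 tert-butyl (2RS,6R)-7-(benzoyloxy)-6-formyl-6-(4-isopropyl-3,5-dimethoxyphenyl)-2-methylheptanoate
Product: 11 9-tert-butyl 1-methyl (2E,4R,8RS)-4-[(benzoyloxy)methyl]-4-(4-isopropyl-3,5-dimethoxyphenyl)-8-methylnon-2-enedioate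
Conditions: trimethyl phosphonoacetate (1.5 equiv), NaH (1.4 equiv), THF, 0 °C → rt
Reagents that add atoms: trimethyl phosphonoacetate, COC(=O)CP(=O)(OC)OC
Why: Horner–Wadsworth–Emmons olefination, E-selective for a stabilised phosphonate anion and a bulky α-quaternary aldehyde, installs C6–C7 as the Michael acceptor.

Step 8
Reactants: 11 9-tert-butyl 1-methyl (2E,4R,8RS)-4-[(benzoyloxy)methyl]-4-(4-isopropyl-3,5-dimethoxyphenyl)-8-methylnon-2-enedioate
Product: 12 9-tert-butyl 1-methyl (2E,4R,8RS)-4-(hydroxymethyl)-4-(4-isopropyl-3,5-dimethoxyphenyl)-8-methylnon-2-enedioate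
Conditions: K2CO3 (0.3 equiv), MeOH, 0 °C → rt
Reagents that add atoms: none
Why: base-catalysed methanolysis (transesterification) of the benzoate; the methyl enoate is unchanged in methanol, the tert-butyl ester is inert, and the freed alkoxide cannot reach the (E)-ester carbonyl.

Step 9
Reactants: 12 9-tert-butyl 1-methyl (2E,4R,8RS)-4-(hydroxymethyl)-4-(4-isopropyl-3,5-dimethoxyphenyl)-8-methylnon-2-enedioate
Product: 13 9-tert-butyl 1-methyl (2E,4R,8RS)-4-(4-isopropyl-3,5-dimethoxyphenyl)-8-methyl-4-[(tosyloxy)methyl]non-2-enedioate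
Conditions: TsCl (1.5 equiv), Et3N (2 equiv), DMAP (0.1 equiv), CH2Cl2, 0 °C → rt
Reagents that add atoms: p-toluenesulfonyl chloride, Cc1ccc(cc1)S(=O)(=O)Cl
Why: sulfonylation of the primary alcohol; a tosylate is chosen because it has no acidic α-hydrogen and, being neopentyl, should stay inert to base and to external nucleophiles until a carboxylate is placed next to it.

Step 10
Reactants: 13 9-tert-butyl 1-methyl (2E,4R,8RS)-4-(4-isopropyl-3,5-dimethoxyphenyl)-8-methyl-4-[(tosyloxy)methyl]non-2-enedioate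
Product: 14 (2RS,6R,7E)-6-(4-isopropyl-3,5-dimethoxyphenyl)-9-methoxy-2-methyl-9-oxo-6-[(tosyloxy)methyl]non-7-enoic acid
Conditions: TFA/CH2Cl2 (1:4), 0 °C → rt
Reagents that add atoms: none
Why: acidolysis of the tert-butyl ester (E1 loss of isobutene) frees the C19 acid while the methyl enoate and the tosylate are stable to acid; the ring positions ortho to the quaternary carbon are too crowded for tert-butylation.

Step 11
Reactants: 14 (2RS,6R,7E)-6-(4-isopropyl-3,5-dimethoxyphenyl)-9-methoxy-2-methyl-9-oxo-6-[(tosyloxy)methyl]non-7-enoic acid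
Product: 16 methyl 2-[(1S,5R,9R)-5-(4-isopropyl-3,5-dimethoxyphenyl)-1-methyl-2-oxo-3-oxabicyclo[3.3.1]nonan-9-yl]acetate, via lithium carboxylate Michael adduct 15 (not isolated)
Conditions: LDA (2.3 equiv), THF–DMPU, −78 → 0 °C; t-BuOH (1.5 equiv), 0 °C; then 45 °C
Reagents that add atoms: none
Why: LDA (2 equiv) converts the acid into its enediolate, and C4 adds 6-exo-trig to C5 of the (E)-enoate, closing ring A (intramolecular Michael addition; closest known type: Michael cyclisations of ester and carboxylic acid enolates onto enoates). After t-BuOH has protonated the C6 ester enolate, the C19 carboxylate, now 1,3-diaxial to C20, displaces the tosylate 6-exo-tet and closes the δ-lactone (SN2 lactonisation of a syn-axial carboxylate onto a primary sulfonate), so ring A and the 3-oxabicyclo[3.3.1]nonan-2-one form in one flask. C5 should be set by the C10 stereocentre through a chair transition state with the enoate arm equatorial and the aryl group anti to the forming bond (Felkin–Anh-type), which leaves CH2OTs axial and H-5 anti to C20, as the trans A/B fusion requires. C4 should be set because the flat enediolate terminus, not the methyl group, takes the pseudo-axial site beside the axial CH2OTs, where lithium can bridge carboxylate and sulfonate oxygens, and only this epimer can lactonise. The step needs Michael addition to precede any alkylation at C20 and O-alkylation to come from the carboxylate only: the neopentyl tosylate is inert to SN2 at or below 0 °C, the enoate has no γ-hydrogen and a hindered β-carbon toward LDA, and the proton quench removes the competing ester enolate before warming.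

Step 12
Reactants: 16 methyl 2-[(1S,5R,9R)-5-(4-isopropyl-3,5-dimethoxyphenyl)-1-methyl-2-oxo-3-oxabicyclo[3.3.1]nonan-9-yl]acetate
Product: 17 2-[(1S,5R,9R)-5-(4-isopropyl-3,5-dimethoxyphenyl)-1-methyl-2-oxo-3-oxabicyclo[3.3.1]nonan-9-yl]acetic acid
Conditions: LiI (5 equiv), EtOAc, reflux; then 1 M HCl
Reagents that add atoms: none
Why: SN2 demethylation of the methyl ester by iodide, which should spare the lactone because its O-alkyl carbon (C20) is neopentyl and no acyl attack is involved.

Step 13
Reactants: 17 2-[(1S,5R,9R)-5-(4-isopropyl-3,5-dimethoxyphenyl)-1-methyl-2-oxo-3-oxabicyclo[3.3.1]nonan-9-yl]acetic acid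
Product: 20 (4S,5R,10R)-14-hydroxy-12-methoxy-7-oxoabieta-8,11,13-trien-19,20-olide, via acid chloride 18 (not isolated), via 14-O-methyl ketone 19 (not isolated)
Conditions: (COCl)2 (1.5 equiv), DMF (cat.), CH2Cl2, 0 °C → rt, evaporate; then BCl3 (3 equiv), CH2Cl2, −78 → 0 °C; aq. NaHCO3
Reagents that add atoms: none
Why: intramolecular Friedel–Crafts acylation closes ring B (C7–C8) at either of the two equivalent positions ortho to C9, each activated by an ortho and a para methoxy group, and BCl3 then cleaves only the methyl ether peri to the new ketone through its six-membered chelate; no stereocentre is formed, and the trans A/B fusion follows from C5 and C10.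

Step 14
Reactants: 20 (4S,5R,10R)-14-hydroxy-12-methoxy-7-oxoabieta-8,11,13-trien-19,20-olide
Product: 22 (4S,5R,10R)-11,14-dihydroxy-12-methoxy-7-oxoabieta-8,11,13-trien-19,20-olide (CNP0159814.2), via quinone 21 (not isolated)
Conditions: Fremy's salt (2.5 equiv), KH2PO4 buffer, acetone–H2O, 0 °C → rt; then Na2S2O4 (aq), EtOAc, rt, under argon
Reagents that add atoms: potassium nitrosodisulfonate (Fremy's salt), [K+].[K+].[O-]S(=O)(=O)N([O])S(=O)(=O)[O-]
Why: Teuber oxidation of a phenol with a free para position (C11, the only ring CH; both ortho positions are substituted) should give the 11,14-p-quinone, and dithionite reduction returns the aromatic ring as the hydroquinone without touching the C12 methyl ether.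

**Compound list**

1 | tert-butyl propanoate | CCC(=O)OC(C)(C)C | starting material
2 | 1,3-diiodopropane | ICCCI | starting material
3 | tert-butyl (2RS)-5-iodo-2-methylpentanoate | CC(CCCI)C(=O)OC(C)(C)C | intermediate
4 | 5-bromo-2-isopropyl-1,3-dimethoxybenzene | COc1cc(Br)cc(OC)c1C(C)C | starting material
5 | dimethyl malonate | COC(=O)CC(=O)OC | starting material
6 | dimethyl 2-(4-isopropyl-3,5-dimethoxyphenyl)malonate | COC(=O)C(C(=O)OC)c1cc(OC)c(C(C)C)c(OC)c1 | intermediate
7 | dimethyl 2-[(4RS)-5-(tert-butoxy)-4-methyl-5-oxopentyl]-2-(4-isopropyl-3,5-dimethoxyphenyl)malonate | COC(=O)C(CCCC(C)C(=O)OC(C)(C)C)(C(=O)OC)c1cc(OC)c(C(C)C)c(OC)c1 | intermediate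
8 | tert-butyl (2RS)-7-hydroxy-6-(hydroxymethyl)-6-(4-isopropyl-3,5-dimethoxyphenyl)-2-methylheptanoate | CC(CCCC(CO)(CO)c1cc(OC)c(C(C)C)c(OC)c1)C(=O)OC(C)(C)C | intermediate
9 | tert-butyl (2RS,6S)-7-(benzoyloxy)-6-(hydroxymethyl)-6-(4-isopropyl-3,5-dimethoxyphenyl)-2-methylheptanoate | CC(CCC[C@@](COC(=O)c1ccccc1)(CO)c1cc(OC)c(C(C)C)c(OC)c1)C(=O)OC(C)(C)C | intermediate
10 | tert-butyl (2RS,6R)-7-(benzoyloxy)-6-formyl-6-(4-isopropyl-3,5-dimethoxyphenyl)-2-methylheptanoate | CC(CCC[C@@](COC(=O)c1ccccc1)(C=O)c1cc(OC)c(C(C)C)c(OC)c1)C(=O)OC(C)(C)C | intermediate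
11 | 9-tert-butyl 1-methyl (2E,4R,8RS)-4-[(benzoyloxy)methyl]-4-(4-isopropyl-3,5-dimethoxyphenyl)-8-methylnon-2-enedioate | CC(CCC[C@@](COC(=O)c1ccccc1)(/C=C/C(=O)OC)c1cc(OC)c(C(C)C)c(OC)c1)C(=O)OC(C)(C)C | intermediate
12 | 9-tert-butyl 1-methyl (2E,4R,8RS)-4-(hydroxymethyl)-4-(4-isopropyl-3,5-dimethoxyphenyl)-8-methylnon-2-enedioate | CC(CCC[C@@](CO)(/C=C/C(=O)OC)c1cc(OC)c(C(C)C)c(OC)c1)C(=O)OC(C)(C)C | intermediate
13 | 9-tert-butyl 1-methyl (2E,4R,8RS)-4-(4-isopropyl-3,5-dimethoxyphenyl)-8-methyl-4-[(tosyloxy)methyl]non-2-enedioate | CC(CCC[C@@](COS(=O)(=O)c1ccc(C)cc1)(/C=C/C(=O)OC)c1cc(OC)c(C(C)C)c(OC)c1)C(=O)OC(C)(C)C | intermediate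
14 | (2RS,6R,7E)-6-(4-isopropyl-3,5-dimethoxyphenyl)-9-methoxy-2-methyl-9-oxo-6-[(tosyloxy)methyl]non-7-enoic acid | CC(CCC[C@@](COS(=O)(=O)c1ccc(C)cc1)(/C=C/C(=O)OC)c1cc(OC)c(C(C)C)c(OC)c1)C(=O)O | intermediate
15 | lithium (1S,2R,3R)-3-(4-isopropyl-3,5-dimethoxyphenyl)-2-(2-methoxy-2-oxoethyl)-1-methyl-3-[(tosyloxy)methyl]cyclohexane-1-carboxylate | COC(=O)C[C@@H]1[C@@](COS(=O)(=O)c2ccc(C)cc2)(c2cc(OC)c(C(C)C)c(OC)c2)CCC[C@]1(C)C(=O)[O-].[Li+] | intermediate (not isolated)
16 | methyl 2-[(1S,5R,9R)-5-(4-isopropyl-3,5-dimethoxyphenyl)-1-methyl-2-oxo-3-oxabicyclo[3.3.1]nonan-9-yl]acetate | COC(=O)C[C@@H]1[C@@]2(c3cc(OC)c(C(C)C)c(OC)c3)CCC[C@]1(C)C(=O)OC2 | intermediate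
17 | 2-[(1S,5R,9R)-5-(4-isopropyl-3,5-dimethoxyphenyl)-1-methyl-2-oxo-3-oxabicyclo[3.3.1]nonan-9-yl]acetic acid | OC(=O)C[C@@H]1[C@@]2(c3cc(OC)c(C(C)C)c(OC)c3)CCC[C@]1(C)C(=O)OC2 | intermediate
18 | 2-[(1S,5R,9R)-5-(4-isopropyl-3,5-dimethoxyphenyl)-1-methyl-2-oxo-3-oxabicyclo[3.3.1]nonan-9-yl]acetyl chloride | ClC(=O)C[C@@H]1[C@@]2(c3cc(OC)c(C(C)C)c(OC)c3)CCC[C@]1(C)C(=O)OC2 | intermediate (not isolated)
19 | (4S,5R,10R)-12,14-dimethoxy-7-oxoabieta-8,11,13-trien-19,20-olide | COc1cc2c(c(OC)c1C(C)C)C(=O)C[C@@H]1[C@]23CCC[C@]1(C)C(=O)OC3 | intermediate (not isolated)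
20 | (4S,5R,10R)-14-hydroxy-12-methoxy-7-oxoabieta-8,11,13-trien-19,20-olide | COc1cc2c(c(O)c1C(C)C)C(=O)C[C@@H]1[C@]23CCC[C@]1(C)C(=O)OC3 | intermediate
21 | (4S,5R,10R)-12-methoxy-7,11,14-trioxoabieta-8,12-dien-19,20-olide | COC1=C(C(C)C)C(=O)C2=C(C1=O)[C@@]13CCC[C@](C)(C(=O)OC3)[C@@H]1CC2=O | intermediate (not isolated)
22 | (4S,5R,10R)-11,14-dihydroxy-12-methoxy-7-oxoabieta-8,11,13-trien-19,20-olide (CNP0159814.2) | COc1c(O)c2c(c(O)c1C(C)C)C(=O)C[C@@H]1[C@]23CCC[C@]1(C)C(=O)OC3 | target

**Step count and risks**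

Total step count: 14. Longest linear sequence: 13 steps (steps 2–14 from 4 and 5; step 1 is a one-step branch that joins in step 3).

Steps most likely to fail:

1. Step 11. The enediolate carbon or C5 may react with poor facial discrimination, so that the carboxylate ends trans to C20 and cannot lactonise; alkylation at C20 by carbon or by the ester enolate oxygen may also overtake the intended sequence. The fallback sets out from 10 and returns at 16; it forms the two bonds in separate steps and fixes the stereochemistry by ring fusion.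
   - Still–Gennari olefination of 10 (bis(2,2,2-trifluoroethyl) (methoxycarbonylmethyl)phosphonate, KHMDS, 18-crown-6, THF, −78 °C) gives 9-tert-butyl 1-methyl (2Z,4R,8RS)-4-[(benzoyloxy)methyl]-4-(4-isopropyl-3,5-dimethoxyphenyl)-8-methylnon-2-enedioate F1.
   - K2CO3 in MeOH removes the benzoate, and the freed C20 alkoxide closes onto the cis ester to give tert-butyl (2RS)-5-[(3R)-3-(4-isopropyl-3,5-dimethoxyphenyl)-6-oxo-3,6-dihydro-2H-pyran-3-yl]-2-methylpentanoate F2.
   - LDA (1.1 equiv, THF, −78 °C) forms only the tert-butyl ester enolate, which adds to C5 of the unsaturated lactone from the side of its own tether. The lactone ring should end cis-fused to ring A (H-5 anti to C20), and the ester, held by lithium to the lactone carbonyl on the C20 face, should end syn to C20. This gives tert-butyl (4aR,5S,8aR)-8a-(4-isopropyl-3,5-dimethoxyphenyl)-5-methyl-3-oxo-3,4,4a,5,6,7,8,8a-octahydro-1H-isochromene-5-carboxylate F3.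
   - TFA then gives (4aR,5S,8aR)-8a-(4-isopropyl-3,5-dimethoxyphenyl)-5-methyl-3-oxo-3,4,4a,5,6,7,8,8a-octahydro-1H-isochromene-5-carboxylic acid F4.
   - HCl in MeOH at 50 °C opens the fused lactone as the unhindered methyl ester, and the freed C20 hydroxyl closes onto the syn-axial, hindered C19 acid to give 16.

2. Step 5. Discrimination of the enantiotopic hydroxymethyl groups may be incomplete at a quaternary carbon that carries a long flexible chain, and 1,3-benzoyl migration may erode the enantiomeric purity. The fallback sets out from 8 and returns at 9, replacing catalytic desymmetrisation by resolution. Statistical mono-benzoylation (BzCl 1.0 equiv, pyridine, CH2Cl2, −20 °C, with diol and dibenzoate recycled) gives tert-butyl (2RS,6RS)-7-(benzoyloxy)-6-(hydroxymethyl)-6-(4-isopropyl-3,5-dimethoxyphenyl)-2-methylheptanoate F5. Preparative chromatography on a chiral stationary phase then separates the isomers, and the (6S) fraction is 9.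

3. Step 14. Oxidation of the hydrogen-bonded peri-hydroxy ketone may be sluggish, or the 2-acyl quinone may decompose before it is reduced. The fallback sets out from 20 and returns at 22 without a quinone stage. Elbs persulfate oxidation (K2S2O8, aq. NaOH, 0 °C → rt) should sulfoxylate the free para position to give potassium (4S,5R,10R)-14-hydroxy-12-methoxy-7-oxoabieta-8,11,13-trien-19,20-olid-11-yl sulfate F6; a lactone opened by the base recloses on acidification. Hydrolysis of the aryl sulfate (aq. HCl, dioxane, 60 °C, under argon) then gives 22.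

**Further compounds**

F1 | step 11 | 9-tert-butyl 1-methyl (2Z,4R,8RS)-4-[(benzoyloxy)methyl]-4-(4-isopropyl-3,5-dimethoxyphenyl)-8-methylnon-2-enedioate | CC(CCC[C@@](COC(=O)c1ccccc1)(/C=C\C(=O)OC)c1cc(OC)c(C(C)C)c(OC)c1)C(=O)OC(C)(C)C
F2 | step 11 | tert-butyl (2RS)-5-[(3R)-3-(4-isopropyl-3,5-dimethoxyphenyl)-6-oxo-3,6-dihydro-2H-pyran-3-yl]-2-methylpentanoate | CC(CCC[C@]1(COC(=O)C=C1)c1cc(OC)c(C(C)C)c(OC)c1)C(=O)OC(C)(C)C
F3 | step 11 | tert-butyl (4aR,5S,8aR)-8a-(4-isopropyl-3,5-dimethoxyphenyl)-5-methyl-3-oxo-3,4,4a,5,6,7,8,8a-octahydro-1H-isochromene-5-carboxylate | O=C1C[C@@H]2[C@@](CO1)(c1cc(OC)c(C(C)C)c(OC)c1)CCC[C@]2(C)C(=O)OC(C)(C)C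
F4 | step 11 | (4aR,5S,8aR)-8a-(4-isopropyl-3,5-dimethoxyphenyl)-5-methyl-3-oxo-3,4,4a,5,6,7,8,8a-octahydro-1H-isochromene-5-carboxylic acid | O=C1C[C@@H]2[C@@](CO1)(c1cc(OC)c(C(C)C)c(OC)c1)CCC[C@]2(C)C(=O)O
F5 | step 5 | tert-butyl (2RS,6RS)-7-(benzoyloxy)-6-(hydroxymethyl)-6-(4-isopropyl-3,5-dimethoxyphenyl)-2-methylheptanoate | CC(CCCC(COC(=O)c1ccccc1)(CO)c1cc(OC)c(C(C)C)c(OC)c1)C(=O)OC(C)(C)C
F6 | step 14 | potassium (4S,5R,10R)-14-hydroxy-12-methoxy-7-oxoabieta-8,11,13-trien-19,20-olid-11-yl sulfate | COc1c(OS(=O)(=O)[O-])c2c(c(O)c1C(C)C)C(=O)C[C@@H]1[C@]23CCC[C@]1(C)C(=O)OC3.[K+]
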